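The methylene bridge is cut at its bond to C7 of the quinone-methide carbocycle. Ring A is that carbocycle and ring B its dihydropyran; rings C and D are the arene and dihydropyran of the isochroman half, with primed locants.
Enabling feature: C7 is the only unsubstituted carbon of ring A and the central carbon of the vinylogous acid O=C8–C7=C6–OH, a 1,3-dicarbonyl-type donor. The bridge CH2 on C7' lies between C6'–OH and C8'–OH, and C1'H2 of ring D sits on C8a', ortho to C8'–OH and para to C6'–OH, so both CH2 groups are latent ortho-quinone methide termini.
Ring D is therefore opened as well. The electrophilic partner is an acyclic, unprotected resorcinol with two CH2NMe2 arms and the free side-chain alcohol; heating it with the ring A/B quinone methide closes ring D (O2'–C1') and forms CH2–C7 in one operation.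
Both partners come in one step each from one triol, (2R,3S)-3-(3,5-dihydroxy-2-methylphenyl)butan-2-ol: orthoformate closure gives rings A/B, and a double Mannich reaction gives the bis-amine.
The triol comes from an aryl Grignard reagent and (2S,3S)-2,3-dimethyloxirane (benzylic centre by inversion) followed by a Mitsunobu inversion (carbinol centre). Ring order: arene bought, ring B in step 7, ring D in step 9.

Key step: step 9

Remark: ring A is written as the 8-oxo-6-hydroxy tautomer of the target drawing. It exchanges rapidly with the 6-oxo-8-hydroxy form, which is the same compound. The epoxide is taken as a catalogue single enantiomer.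

Step 1
Reactants: 1 1-bromo-3,5-dimethoxybenzene
Product: 3 2-bromo-4,6-dimethoxybenzaldehyde, via aryl iminium chloride 2 (not isolated)
Conditions: POCl3, DMF, 0 → 90 °C; then H2O
Reagents that add atoms: N,N-dimethylformamide, CN(C)C=O; water, O
Why: Vilsmeier–Haack formylation, in which the chloroiminium ion attacks the position para to one methoxy group and ortho to the other rather than the crowded carbon between the two methoxy groups, and hydrolysis of 2 frees the aldehyde.

Step 2
Reactants: 3 2-bromo-4,6-dimethoxybenzaldehyde
Product: 4 1-bromo-3,5-dimethoxy-2-methylbenzene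
Conditions: Et3SiH (2.5 equiv), TFA, CH2Cl2, 0 °C → rt
Reagents that add atoms: none
Why: Ionic hydrogenation, in which the benzylic cations stabilised by the ortho and para methoxy groups are quenched twice by hydride from the silane while the aryl bromide stays inert.

Step 3
Reactants: 4 1-bromo-3,5-dimethoxy-2-methylbenzene; 5 (2S,3S)-2,3-dimethyloxirane
Product: 7 (2S,3S)-3-(3,5-dimethoxy-2-methylphenyl)butan-2-ol, via aryl Grignard reagent 6 (not isolated)
Conditions: Mg, THF, reflux; then CuI (10 mol %), 5, THF, −30 °C → rt; aq. NH4Cl
Reagents that add atoms: none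
Why: Copper-catalysed SN2 opening of an epoxide by an aryl Grignard reagent, in which backside attack on either of the two equivalent carbons of the C2-symmetric epoxide inverts that carbon and sets the benzylic centre as S while the carbinol carbon keeps its S configuration.

Step 4
Reactants: 7 (2S,3S)-3-(3,5-dimethoxy-2-methylphenyl)butan-2-ol
Product: 8 (2R,3S)-3-(3,5-dimethoxy-2-methylphenyl)butan-2-yl 4-nitrobenzoate
Conditions: 4-O2NC6H4CO2H, PPh3, DIAD, THF, 0 °C → rt
Reagents that add atoms: 4-nitrobenzoic acid, O=C(O)c1ccc(cc1)[N+](=O)[O-]
Why: Mitsunobu reaction in its 4-nitrobenzoic acid variant for hindered alcohols, in which SN2 displacement of the activated hydroxyl inverts the carbinol carbon from S to R, leaves the benzylic centre alone and so gives the threo (2R,3S) relation needed in both halves of the target.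

Step 5
Reactants: 8 (2R,3S)-3-(3,5-dimethoxy-2-methylphenyl)butan-2-yl 4-nitrobenzoate
Product: 9 (2R,3S)-3-(3,5-dihydroxy-2-methylphenyl)butan-2-yl 4-nitrobenzoate
Conditions: BBr3 (4 equiv), CH2Cl2, −78 → 0 °C; then H2O
Reagents that add atoms: none
Why: Lewis-acid cleavage of aryl methyl ethers by bromide attack at the methyl carbon, with the electron-poor ester shielding the secondary C–O bond and the oxygens, being meta to the side-chain carbon, offering no aryl participation that could scramble the stereocentres.

Step 6
Reactants: 9 (2R,3S)-3-(3,5-dihydroxy-2-methylphenyl)butan-2-yl 4-nitrobenzoate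
Product: 10 (2R,3S)-3-(3,5-dihydroxy-2-methylphenyl)butan-2-ol
Conditions: K2CO3 (3 equiv), MeOH, rt, Ar; then 1 M HCl (pH 5)
Reagents that add atoms: none
Why: Base-mediated transesterification of an activated benzoate breaks the acyl–oxygen bond, so the carbinol configuration is retained.

Step 7
Reactants: 10 (2R,3S)-3-(3,5-dihydroxy-2-methylphenyl)butan-2-ol
Product: 12 (3R,4S)-6-hydroxy-3,4,5-trimethyl-3,4-dihydroisochromen-8-one, via 1-ethoxyisochroman acetal 11 (not isolated)
Conditions: HC(OEt)3 (1.1 equiv), TFA (cat.), MeCN, 0 °C → rt
Reagents that add atoms: triethyl orthoformate, CCOC(OCC)OCC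
Why: Acid-catalysed exchange of the secondary alcohol into the orthoformate tethers a dialkoxycarbenium ion beside the ring carbon that is para to one phenol and ortho to the other, so an oxa-Pictet–Spengler-type closure of ring B gives 11, which loses ethanol to the stabilised quinone methide 12 without touching C3 or C4.

Step 8
Reactants: 10 (2R,3S)-3-(3,5-dihydroxy-2-methylphenyl)butan-2-ol
Product: 13 2,4-bis[(dimethylamino)methyl]-5-[(2S,3R)-3-hydroxybutan-2-yl]-6-methylbenzene-1,3-diol
Conditions: Me2N=CH2+ I− (2.2 equiv), K2CO3, MeCN, 0 °C → rt
Reagents that add atoms: N,N-dimethylmethyleneiminium iodide (Eschenmoser's salt), C=[N+](C)C.[I-]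
Why: Double phenolic Mannich reaction with a preformed iminium salt, in which the only two free ring positions are each ortho or para to both phenols, so exhaustive substitution can give a single constitution and the low temperature keeps the arms from eliminating.

Step 9
Reactants: 12 (3R,4S)-6-hydroxy-3,4,5-trimethyl-3,4-dihydroisochromen-8-one; 13 2,4-bis[(dimethylamino)methyl]-5-[(2S,3R)-3-hydroxybutan-2-yl]-6-methylbenzene-1,3-diol
Product: 17 (3R,4S)-7-{[(3R,4S)-6,8-dihydroxy-3,4,5-trimethyl-3,4-dihydro-1H-isochromen-7-yl]methyl}-6-hydroxy-3,4,5-trimethyl-3,4-dihydroisochromen-8-one, via ortho-quinone methide 14 (not isolated), via isochroman Mannich base 15 (not isolated), via ortho-quinone methide 16 (not isolated)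
Conditions: 12 (1.0 equiv), 13 (1.0 equiv), 1,4-dioxane (0.02 M), 100 °C, Ar sparge; then pH 5 buffer
Reagents that add atoms: none
Why: Proton transfer from the vinylogous acid 12 to an amine arm of 13 and heating expel Me2NH (retro-Michael) from the arm next to the side chain to give ortho-quinone methide 14, whose exocyclic CH2 is taken by the side-chain hydroxyl to give 15; loss of the second Me2NH from the arm between the two phenols gives 16, which is attacked by C7 of 12 (Michael addition, or hetero-Diels–Alder addition to the C6=C7 enol followed by hemiketal opening), and rearomatisation of ring C delivers 17. The closest known reaction type is the thermal generation of ortho-quinone methides from phenolic Mannich bases with capture by cyclic 1,3-dicarbonyl carbon nucleophiles, the standard biomimetic entry to methylene-bridged phenolic natural products, combined with the equally familiar intramolecular oxa-Michael capture by a tethered alcohol. Ring D closes in the 6-endo-trig oxa-Michael mode (O2' onto C1' of 14) and is driven by rearomatisation. No stereocentre is formed, and C3, C4, C3' and C4' pass through untouched because none is acidic or ionisable under neutral thermal conditions. The step needs each methylene to find its own nucleophile: the C1' methylene has the hydroxyl held in reach for a strain-free six-membered ring and is screened by the adjacent sec-alkyl branch, so at high dilution closure should outrun bimolecular capture, whereas the bridge methylene has no internal partner, the fully substituted ring C cannot alkylate itself, and any 15 formed early is simply further along the same path. Carbon over oxygen alkylation of 12 is secured because O-benzylation and amine addition at C1 are reversible at this temperature while the C–C bond is not, C7 being the only free carbon of ring A, and sweeping out Me2NH under acid-free conditions guards against enaminone formation and against cyclodehydration to a xanthene.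

Compound list
1 | 1-bromo-3,5-dimethoxybenzene | COc1cc(Br)cc(OC)c1 | starting material
2 | N-[(2-bromo-4,6-dimethoxyphenyl)methylidene]-N-methylmethanaminium chloride | C[N+](C)=Cc1c(Br)cc(OC)cc1OC.[Cl-] | intermediate
3 | 2-bromo-4,6-dimethoxybenzaldehyde | O=Cc1c(Br)cc(OC)cc1OC | intermediate
4 | 1-bromo-3,5-dimethoxy-2-methylbenzene | Cc1c(Br)cc(OC)cc1OC | intermediate
5 | (2S,3S)-2,3-dimethyloxirane | C[C@@H]1O[C@H]1C | starting material
6 | (3,5-dimethoxy-2-methylphenyl)magnesium bromide | Cc1c([Mg]Br)cc(OC)cc1OC | intermediate
7 | (2S,3S)-3-(3,5-dimethoxy-2-methylphenyl)butan-2-ol | O[C@@H](C)[C@@H](C)c1cc(OC)cc(OC)c1C | intermediate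
8 | (2R,3S)-3-(3,5-dimethoxy-2-methylphenyl)butan-2-yl 4-nitrobenzoate | O=C(O[C@H](C)[C@@H](C)c1cc(OC)cc(OC)c1C)c1ccc(cc1)[N+](=O)[O-] | intermediate
9 | (2R,3S)-3-(3,5-dihydroxy-2-methylphenyl)butan-2-yl 4-nitrobenzoate | O=C(O[C@H](C)[C@@H](C)c1cc(O)cc(O)c1C)c1ccc(cc1)[N+](=O)[O-] | intermediate
10 | (2R,3S)-3-(3,5-dihydroxy-2-methylphenyl)butan-2-ol | O[C@H](C)[C@@H](C)c1cc(O)cc(O)c1C | intermediate
11 | (3R,4S)-1-ethoxy-3,4,5-trimethyl-3,4-dihydro-1H-isochromene-6,8-diol, C1 epimers | CCOC1O[C@H](C)[C@@H](C)c2c(C)c(O)cc(O)c12 | intermediate
12 | (3R,4S)-6-hydroxy-3,4,5-trimethyl-3,4-dihydroisochromen-8-one (decarboxycitrinin) | CC1=C2C(=CO[C@H](C)[C@H]2C)C(=O)C=C1O | intermediate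
13 | 2,4-bis[(dimethylamino)methyl]-5-[(2S,3R)-3-hydroxybutan-2-yl]-6-methylbenzene-1,3-diol | O[C@H](C)[C@@H](C)c1c(CN(C)C)c(O)c(CN(C)C)c(O)c1C | intermediate
14 | 2-[(dimethylamino)methyl]-3-hydroxy-5-[(2S,3R)-3-hydroxybutan-2-yl]-4-methyl-6-methylidenecyclohexa-2,4-dien-1-one | O[C@H](C)[C@@H](C)C1=C(C)C(O)=C(CN(C)C)C(=O)C1=C | intermediate
15 | (3R,4S)-7-[(dimethylamino)methyl]-3,4,5-trimethyl-3,4-dihydro-1H-isochromene-6,8-diol | CN(C)Cc1c(O)c(C)c2c(c1O)CO[C@H](C)[C@H]2C | intermediate
16 | (3R,4S)-8-hydroxy-3,4,5-trimethyl-7-methylidene-3,4-dihydro-1H-isochromen-6(7H)-one | C=C1C(=O)C(C)=C2[C@H](C)[C@@H](C)OCC2=C1O | intermediate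
17 | (3R,4S)-7-{[(3R,4S)-6,8-dihydroxy-3,4,5-trimethyl-3,4-dihydro-1H-isochromen-7-yl]methyl}-6-hydroxy-3,4,5-trimethyl-3,4-dihydroisochromen-8-one | CC1=C2C(=CO[C@H](C)[C@H]2C)C(=O)C(Cc2c(O)c(C)c3c(c2O)CO[C@H](C)[C@H]3C)=C1O | target

Total step count: 9. Longest linear sequence: 8 (steps 1 to 6, then step 7 or step 8, then step 9).

Steps most likely to fail

1. Step 9. The external carbon nucleophile may capture the ring D methylene before the hydroxyl closes. The ortho-quinone methides may dimerise, or the liberated amine may add persistently to C1 of ring B. The fallback takes the ring closure out of the union. It sets out from 10. An oxa-Pictet–Spengler cyclisation with paraformaldehyde (1 equiv) and catalytic TFA in CH2Cl2 should give (3R,4S)-3,4,5-trimethyl-3,4-dihydro-1H-isochromene-6,8-diol F1. Its single free aromatic position, C7, is aminomethylated with one equivalent of N,N-dimethylmethyleneiminium iodide and K2CO3. The fallback comes back to the route at 15, now isolated and purified. Heating 15 with 12 in dioxane then involves only one ortho-quinone methide (16) and only one possible nucleophile pairing.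

2. Step 7. The unblocked nucleophilic C7 may be formylated a second time, or it may attack the electrophilic C1 of a second molecule under acid, leading to self-condensation. The fallback installs the formyl carbon while both phenols are still masked. It sets out from 8. Vilsmeier–Haack formylation (POCl3, DMF) at the position para to one methoxy group should give (2R,3S)-3-(2-formyl-3,5-dimethoxy-6-methylphenyl)butan-2-yl 4-nitrobenzoate F2. BBr3 then gives (2R,3S)-3-(2-formyl-3,5-dihydroxy-6-methylphenyl)butan-2-yl 4-nitrobenzoate F3. Methanolysis with K2CO3 in MeOH frees the alcohol, which on acidification to pH 5 should close to the lactol and lose water. The fallback comes back to the route at 12.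

3. Step 3. Attack of the ortho-methyl aryl nucleophile on a 2,3-disubstituted epoxide may be slow. Halohydrin formation by magnesium halide, or Lewis-acid rearrangement of the epoxide to butanone, could then take over. The fallback builds the stereodiad on an alkene and sets out from 4. Suzuki–Miyaura coupling with potassium (Z)-but-2-en-2-yltrifluoroborate (Pd(dppf)Cl2, Cs2CO3, THF–H2O) should give 1-[(E)-but-2-en-2-yl]-3,5-dimethoxy-2-methylbenzene F4 with retention of geometry. Asymmetric hydroboration with monoisopinocampheylborane prepared from (−)-α-pinene, then NaOH/H2O2, should give (2R,3S)-3-(3,5-dimethoxy-2-methylphenyl)butan-2-ol F5. Syn addition to the E alkene fixes the threo relation, and the reagent fixes the absolute sense. Acylation with 4-nitrobenzoyl chloride and pyridine brings the fallback back to the route at 8, whose recrystallisation should raise the enantiomeric purity. The Mitsunobu step is then no longer needed.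

Further compounds
F1 | step 9 | (3R,4S)-3,4,5-trimethyl-3,4-dihydro-1H-isochromene-6,8-diol | Cc1c(O)cc(O)c2c1[C@H](C)[C@@H](C)OC2
F2 | step 7 | (2R,3S)-3-(2-formyl-3,5-dimethoxy-6-methylphenyl)butan-2-yl 4-nitrobenzoate | O=C(O[C@H](C)[C@@H](C)c1c(C=O)c(OC)cc(OC)c1C)c1ccc(cc1)[N+](=O)[O-]
F3 | step 7 | (2R,3S)-3-(2-formyl-3,5-dihydroxy-6-methylphenyl)butan-2-yl 4-nitrobenzoate | O=C(O[C@H](C)[C@@H](C)c1c(C=O)c(O)cc(O)c1C)c1ccc(cc1)[N+](=O)[O-]
F4 | step 3 | 1-[(E)-but-2-en-2-yl]-3,5-dimethoxy-2-methylbenzene | C/C=C(\C)c1cc(OC)cc(OC)c1C
F5 | step 3 | (2R,3S)-3-(3,5-dimethoxy-2-methylphenyl)butan-2-ol | O[C@H](C)[C@@H](C)c1cc(OC)cc(OC)c1C
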